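**One-step world.** In a one-step world you would simply titrate: each reagent opens one substrate, and the opened amount follows the charge until substrate is used up. Here are the flasks and the question.

common to all: substrate 0.37 M; partner 0.389 M

| run | reagent | remark | time |
|---|---|---|---|
| grey | 0.13 M | run made earlier |  |
| amber | 0.50 M | run made earlier |  |
| teal | 2.1 M | run made earlier |  |
| east | 0.150 M |  | 6.0 h |
| south-west | 0.300 M |  | 6.0 h |
| south-east | 0.600 M |  | 6.0 h |
| north | 1.20 M |  | 6.0 h |
| north-east | 2.00 M |  | 6.0 h |

- grey (time / h: open intermediate / %, target / %): 0.833: 30.5, 0.6; 1.50: 30.1, 1.5; 2.50: 29.4, 2.6; 3.00: 30.1, 2.5; 4.00: 29.7, 2.3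
- amber (time / h: open intermediate / %, target / %): 0.833: 83.0, 9.9; 1.50: 80.5, 16.5; 2.50: 77.3, 20.8; 3.00: 76.8, 22.0; 4.00: 76.1, 23.5
- teal (time / h: open intermediate / %, target / %): 0.833: 59.8, 39.4; 1.50: 48.2, 51.5; 2.50: 42.5, 58.2; 3.00: 41.0, 58.7; 4.00: 40.3, 59.7

(scatter of a reading: 0.3 percentage points)

- a reading or a percentage of target counts all its forms, free or not
- "hardly changes" means that all values lie within two and a half points (for a concentration: within two and a half percent of the largest)

- amount of open intermediate at the end, in percent of the substrate charged for east, south-west, south-east, north, north-east, in this order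
- how the row runs (falls, then rises / rises all the way / falls all the way / rises, then falls / hardly changes)

**Two rates.** Read the grey run at 3.00 h. Open intermediate and target together hold 32.6% of the substrate, which is 0.121 M opened from 0.13 M of reagent. Call substrate opened per reagent charged the opening share, 92.8%. The rest of the grey reagent went some way you cannot see, so two rates compete for reagent: opening and that other use. Their ratio, a selectivity factor, reads 12.9 in grey. But opening needs substrate, so this ratio should drift down as substrate thins, and the share should sag in a flask that opens more.

**My reckoning.** The opened percentage should be the share times c(reagent)/c(substrate), with reagent as limiting reagent up to 0.399 M. That gives 37.6% opened in east and, before any sag, 75.2% in south-west. Above that charge, amber's sum reaches 99.6%, yet open intermediate stands at 76.1% in amber and 40.3% in teal, while target climbs. So I expect a rise, then a fall, turning near 0.399 M.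

**The forecast.** It gave 34.5%, 69%, 64%, 45% and 41% of open intermediate, rises, then falls, holding that “opening consumes reagent about 1:1”.

**The result.** The flasks give 33.5%, 62.8%, 65.9%, 45.1% and 41.3%: rises, then falls.

    reagent + partner → second intermediate (k = 0.0290 M⁻¹ min⁻¹)
    2 second intermediate → homo product (k = 0.0380 M⁻¹ min⁻¹)
    substrate + reagent → open intermediate (k = 0.330 M⁻¹ min⁻¹)
    partner → decomposed reagent (k = 0.00740 min⁻¹)
    crystals ⇌ target, rate k5*(cs5 - [target]) while solid is left; crystals form when [target] > cs5 (solubility = 0.200 M, k = 2.40 min⁻¹)
    open intermediate + second intermediate ⇌ target (K = 58.0 M⁻¹, k = 0.0890 M⁻¹ min⁻¹)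

**Share tested.** East opened 36.7% against the 37.6% reckoned. South-west opened 71.4%, less than the 75.2% reckoned, which is the expected sag. The row turns at 0.44 M, against 0.399 M. The main reason for east's low value is the depletion of reagent, with 0% of its charge left at 6.00 h: east's open intermediate, 33.5% as it ran, reaches 67.4% without that depletion.

The earlier runs and the new flask come from a simulation for substances that don't exist; scatter was added.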